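**Proposed synthesis of CNP0218554.0 (23): ring A by cyclobutenone ring expansion**

## The problem

Compound 23 is a flavone, 2-(3,5-dihydroxy-4-methoxyphenyl)-7-hydroxy-5,8-dimethoxy-4H-chromen-4-one. A pyranone ring C is fused through C4a–C8a to a benzene ring A that carries oxygen on every carbon except C6, and is joined at C2 to a symmetric ring B. There is no stereocentre, so the difficulty is regiochemical: six aryl–oxygen bonds must be set, three as methyl ethers (O5, O8, O4') and three as free phenols (O7, O3', O5'). The 5,7,8-pattern of ring A is awkward to reach from a benzene because three neighbouring oxygens (O7, O8, O1) must be told apart. Stereocentres that appear on the way (C2 and C4 of a reduced ring C) are transient; they control nothing in the target and only have to survive until ring C is oxidised. The fragile points are: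

- the C5 methoxy group peri to the C4 carbonyl, which boron and aluminium halides cleave first, so late ether cleavage by Lewis acids is excluded;
- the C2=C3 bond toward hydrogenation;
- any 5,8-dihydroxy intermediate toward air;
- the ring B phenols toward quinone oxidants.

What opens the structure to ring construction is ring A itself. Para oxygens on C5 and C8, a third oxygen on C7 next to C8, hydrogen on C6 and the ring oxygen on C8a are exactly the array produced when an alkoxycyclobutenedione is joined to an α-oxygenated alkenyl anion and the adduct is ring-expanded, with C8–C8a and C5–C4a as the two new bonds.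

## Retrosynthesis

**23 from 22.** The three benzyl–oxygen bonds at O7, O3' and O5' are cut. With benzyl on every future phenol and methyl on O5, O8 and O4', one neutral hydrogenolysis ends the synthesis and no Lewis acid comes near the C5 methoxy group. Flavone 22 has no free phenol and is easy to handle. The forward reaction must remove three benzyl groups without saturating C2=C3.

**22 from 20.** Ring C is taken back two oxidation levels: the C4 carbonyl to a carbinol and C2=C3 to a single bond, through flavanone 21. This is the price of the ring A construction, because only a reduced ring C offers an enol ether carbon (the future C8a) that can be metallated. Flavan-4-ol 20 has two disposable stereocentres and no free phenol. The forward reaction asks a quinone oxidant to oxidise the electron-rich benzylic carbinol and then dehydrogenate C2–C3.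

**20 from 18, and 18 from 17.** The two ring B benzyl ethers and the C4 hydroxyl of 20 are traced to the three silyl ethers of 18, through triol 19. Ring B cannot carry benzyl ethers when the enol ether is lithiated, and cannot carry free phenols when ring C is oxidised, so the exchange is placed between these two events and done in one operation. The O5 and O8 methyl groups are then cut to give hydroquinone 17. Methylation at the flavan stage needs no selectivity, since the hydroquinone hydroxyls are the only free ones, and O5 is not yet hydrogen-bonded to a carbonyl.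

**17 from 9 and 13.** C8–C8a and C5–C4a are cut. Against the neighbouring cuts through ring C (C4–C3, O1–C2, O1–C8a), which all start from a pre-oxygenated benzene, this one makes ring A and places all four of its oxygens by connectivity. Dihydropyran 9 contains rings B and C with two relative stereocentres. Semisquarate 13 is a four-carbon piece that supplies C5–C8 with three oxygens. The forward reaction requires lithiation of 9 at the enol ether carbon (14), 1,2-addition to the ketone carbonyl of 13 (15), and thermal ring opening to ketene 16 followed by six-electron closure.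

**13 from 11 and 10.** One benzyloxy-bearing carbon of dibenzyl squarate 11 is converted into C–H by hydride addition and acid-induced transposition through 12. Ester 11 comes from squaric acid 10 by double esterification. The ester group is benzyl because its oxygen becomes O7 and must fall in the final hydrogenolysis.

**9 from 8, 7, and 4 plus 5.** The C4 silyl ether is cut to alcohol 8 and the carbinol is traced to enone 7. Ring C of 7 is opened by a hetero-Diels–Alder disconnection (O1–C6 and C2–C3 of the pyranone) to aldehyde 4 and siloxydiene 5, through cycloadduct 6. This forms ring C in one step from an aldehyde; lactone- or aldol-based routes to the same ring are longer. The reduction must be 1,2-selective, and the silylation must use a group without Si–CH3.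

**4 from 3, 2 and 1.** Aldehyde 4 is reached by functional group changes from commercial ester 1: silylation of both phenols, reduction and re-oxidation.

## Roads not taken

**Alternative 1:** Ring C is cut at C4–C3 and O1–C2. The key step joins the fully substituted salicylaldehyde A2 with the ring B sulfoxonium ylide A3 under a trivalent rhodium catalyst. The phenol directs insertion into the formyl C–H bond, the acyl–rhodium species takes up the carbene released from A3 (C4–C3), and cyclodehydration (O1–C2) gives flavone A1.

- Merits: A1 is the same compound as 22, so this road arrives at the flavone oxidation level with all phenols benzylated, one hydrogenolysis from 23. It is highly convergent.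
- Weak points: all regiochemistry is loaded onto A2, a pentasubstituted benzene whose three neighbouring oxygens must be differentiated as free, methyl and benzyl. Its formyl group is flanked on both sides, which crowds the metallacycle, and very electron-rich acyl–metal species are prone to decarbonylation.
- Comparison: from A2 and A3 this road is clearly shorter (two steps to 23, against five from 9 and 13) and needs no oxidation-level adjustment. The chosen plan sets against this the fact that its ring A is made from squaric acid with each oxygen fixed by the bond-forming events, whereas A2 would have to be prepared by several selectivity-dependent steps. It also uses no noble-metal catalyst at the convergent step.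

**Alternative 2:** The cut is O1–C8a. Diketone A5 carries a ring A with methoxy groups at C5 and C8 and hydrogen at C8a. A ceric oxidant removes both methyl groups to give acylquinone A6, the enol oxygen of the diketone adds to C8a, and tautomerisation gives the 5,8-dihydroxyflavone A4.

- Merits: ring A needs only three oxygens before the key step, the fourth being introduced by the oxidation, and A5 should be available quickly by acylation chemistry. In step count this is probably the shortest of the four plans.
- Weak points: the oxidant must discriminate ring A from the equally electron-rich ring B and from the enolised diketone. The methyl groups removed in the key step must be put back, and in A4 the C5 hydroxyl is hydrogen-bonded to the C4 carbonyl and slow to alkylate. A4 is an air-sensitive hydroquinone at the most advanced stage.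
- Comparison: the chosen plan also methylates a hydroquinone, but on flavan 17 where O5 is not chelated. No advanced intermediate meets a one-electron oxidant in the presence of ring B, and no ether is cleaved only to be re-formed.

**Alternative 3:** Ring C is cut at C4a–C4, C4–C3 and O1–C2. Under zerovalent palladium the iodoresorcinol A8 undergoes oxidative addition, inserts carbon monoxide A10 and couples with the ring B alkyne A9. The ortho hydroxyl then closes ring C by conjugate addition to give flavone A7.

- Merits: three components are joined in one operation, the C7 hydroxyl is carried free, and A7 is two benzyl groups away from 23. In convergence it is the best of the four plans.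
- Weak points: A8 is a tetraoxygenated iodoarene with both ortho positions occupied, so oxidative addition is slow. Its free phenols can intercept the acylpalladium intermediate. Ring closure can go 5-exo as well as 6-endo, which leaves the ring size of ring C open to doubt. A8 itself requires a scarce tetraoxygenated benzene.
- Comparison: the chosen plan is longer after its key step. It sets against this a ring C whose size is fixed by a cycloaddition, a ring A built from a cheap four-carbon unit, and no handling of a toxic gas under pressure.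

Key step: step 9

Assumption: all compounds with stereocentres (6–9, 12, 14–21) are racemic; the SMILES show one enantiomer, only the cis relation of C2 and C4 matters, and both centres are removed in step 12.

## Route

Step 1
Reactants: 1 methyl 3,5-dihydroxy-4-methoxybenzoate
Product: 2 methyl 4-methoxy-3,5-bis(triisopropylsilyloxy)benzoate
Conditions: TIPSCl, imidazole, DMF, rt
Reagents that add atoms: chlorotriisopropylsilane, CC(C)[Si](Cl)(C(C)C)C(C)C
Why: Silylation of two equivalent phenols under imidazole catalysis. The triisopropylsilyl group has no Si–CH3, shields the ring B ortho positions and tolerates the alkyllithium of step 9.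

Step 2
Reactants: 2 methyl 4-methoxy-3,5-bis(triisopropylsilyloxy)benzoate
Product: 3 [4-methoxy-3,5-bis(triisopropylsilyloxy)phenyl]methanol
Conditions: i-Bu2AlH, CH2Cl2, −78 → 0 °C
Reagents that add atoms: none
Why: Aluminium hydride reduction of an aryl ester to the benzylic alcohol; aryl silyl ethers are inert to the reagent at low temperature.

Step 3
Reactants: 3 [4-methoxy-3,5-bis(triisopropylsilyloxy)phenyl]methanol
Product: 4 4-methoxy-3,5-bis(triisopropylsilyloxy)benzaldehyde
Conditions: MnO2, CH2Cl2, rt
Reagents that add atoms: none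
Why: Heterogeneous oxidation of a benzylic alcohol by MnO2 stops at the aldehyde and leaves silyl ethers untouched.

Step 4
Reactants: 4 4-methoxy-3,5-bis(triisopropylsilyloxy)benzaldehyde; 5 (E)-1-methoxy-3-(trimethylsilyloxy)buta-1,3-diene
Product: 7 2-[4-methoxy-3,5-bis(triisopropylsilyloxy)phenyl]-2,3-dihydro-4H-pyran-4-one (racemic), via methoxy silyloxy dihydropyran cycloadduct 6 (not isolated)
Conditions: ZnCl2, THF, rt; then TFA, CH2Cl2, 0 °C
Reagents that add atoms: none
Why: Lewis acid-catalysed hetero-Diels–Alder reaction of an aryl aldehyde with Danishefsky's diene forms O1–C6 and C2–C3 of ring C. Brief acid treatment expels methanol and the trimethylsilyl group from 6 to give the enone. The C2 stereocentre is formed racemic.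

Step 5
Reactants: 7 2-[4-methoxy-3,5-bis(triisopropylsilyloxy)phenyl]-2,3-dihydro-4H-pyran-4-one
Product: 8 cis-(2S*,4S*)-2-[4-methoxy-3,5-bis(triisopropylsilyloxy)phenyl]-3,4-dihydro-2H-pyran-4-ol (racemic)
Conditions: NaBH4, CeCl3·7H2O, MeOH/CH2Cl2, −78 °C
Reagents that add atoms: none
Why: Luche 1,2-reduction of the vinylogous ester carbonyl. Hydride attacks axially on the half-chair with the aryl group pseudo-equatorial, so C4 is set cis to C2 by substrate control; the configuration is of no later consequence.

Step 6
Reactants: 8 cis-(2S*,4S*)-2-[4-methoxy-3,5-bis(triisopropylsilyloxy)phenyl]-3,4-dihydro-2H-pyran-4-ol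
Product: 9 cis-(2S*,4S*)-2-[4-methoxy-3,5-bis(triisopropylsilyloxy)phenyl]-4-(triisopropylsilyloxy)-3,4-dihydro-2H-pyran (racemic)
Conditions: TIPSOTf, 2,6-lutidine, CH2Cl2, −78 → 0 °C
Reagents that add atoms: triisopropylsilyl trifluoromethanesulfonate, CC(C)[Si](C(C)C)(C(C)C)OS(=O)(=O)C(F)(F)F
Why: Silyl triflate silylation of a secondary allylic alcohol, as used for glycal hydroxyls. The hindered base keeps the medium non-acidic so the allylic enol ether does not ionise.

Step 7
Reactants: 10 squaric acid (3,4-dihydroxycyclobut-3-ene-1,2-dione)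
Product: 11 3,4-bis(benzyloxy)cyclobut-3-ene-1,2-dione
Conditions: BnOH, toluene, reflux, Dean–Stark
Reagents that add atoms: benzyl alcohol, OCc1ccccc1
Why: Azeotropic esterification of the strongly acidic vinylogous diacid, the standard access to dialkyl squarates.

Step 8
Reactants: 11 3,4-bis(benzyloxy)cyclobut-3-ene-1,2-dione
Product: 13 3-(benzyloxy)cyclobut-3-ene-1,2-dione, via 4-hydroxycyclobutenone 12 (not isolated)
Conditions: LiAlH(OtBu)3, THF, −78 → −20 °C; then conc. HCl (cat.), CH2Cl2, rt
Reagents that add atoms: none
Why: The hindered hydride adds once to a carbonyl of the squarate to give 12. Acid then induces allylic transposition with loss of benzyl alcohol to the semisquarate, the known route to alkyl semisquarates from dialkyl squarates.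

Step 9
Reactants: 9 cis-(2S*,4S*)-2-[4-methoxy-3,5-bis(triisopropylsilyloxy)phenyl]-4-(triisopropylsilyloxy)-3,4-dihydro-2H-pyran; 13 3-(benzyloxy)cyclobut-3-ene-1,2-dione
Product: 17 cis-(2S*,4S*)-7-(benzyloxy)-2-[4-methoxy-3,5-bis(triisopropylsilyloxy)phenyl]-4-(triisopropylsilyloxy)chromane-5,8-diol (racemic), via C6-lithiated dihydropyran 14 (not isolated), via 4-hydroxycyclobutenone adduct 15 (not isolated), via (Z)-dienylketene 16 (not isolated)
Conditions: t-BuLi, THF, −78 → 0 °C; 13, THF, −78 °C; aq. NH4Cl; crude adduct in toluene, 110 °C, argon; aq. Na2S2O4 work-up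
Reagents that add atoms: none
Why: t-BuLi removes the vinyl hydrogen at C6 of 9 next to the ring oxygen, as in the lithiation of silyl-protected glycals, to give 14. Alkenyllithium 14 adds 1,2 to the ketone-like carbonyl of 13, the one flanked by the benzyloxy-bearing carbon, and forms C8–C8a in 15; the other carbonyl is a deactivated vinylogous ester, which places the benzyloxy group at C7 next to C8. At 110 °C 15 opens by conrotatory four-electron electrocyclic ring opening with the hydroxyl turning outward, so the pyranyl group turns inward and (Z)-dienylketene 16 results. Ring A then closes by thermal six-electron electrocyclisation of the ketene carbon onto C5 of the pyran (C5–C4a, a six-membered carbocycle), and tautomerisation gives hydroquinone 17. The closest known reaction type is the Moore rearrangement of 4-alkenyl-4-hydroxycyclobutenones, made from lithiated cyclic enol ethers and alkoxycyclobutenediones, to annulated hydroquinones. No lasting stereocentre is created: the carbinol centre of 15 is destroyed on ring opening and the cis C2/C4 pair of 9 is carried through unchanged. Three selectivities are needed: C6 over the benzylic C2–H in the lithiation (sp2 C–H acidity and coordination to the ring oxygen, an electron-rich aryl group that disfavours the benzylic anion, silyl groups without Si–CH3); ketone over vinylogous ester in the addition (electronic bias of 13); and outward rotation of the hydroxyl in the ring opening (donor torquoselectivity). The hydroquinone is kept under argon and washed with dithionite because it is easily oxidised.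

Step 10
Reactants: 17 cis-(2S*,4S*)-7-(benzyloxy)-2-[4-methoxy-3,5-bis(triisopropylsilyloxy)phenyl]-4-(triisopropylsilyloxy)chromane-5,8-diol
Product: 18 cis-(2S*,4S*)-7-(benzyloxy)-5,8-dimethoxy-2-[4-methoxy-3,5-bis(triisopropylsilyloxy)phenyl]-4-(triisopropylsilyloxy)chromane (racemic)
Conditions: MeI, K2CO3, acetone, 50 °C, argon
Reagents that add atoms: iodomethane, CI
Why: Williamson methylation of the only two free hydroxyls. O5 is not yet chelated to a carbonyl, and the mild heterogeneous base leaves the hindered aryl silyl ethers intact.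

Step 11
Reactants: 18 cis-(2S*,4S*)-7-(benzyloxy)-5,8-dimethoxy-2-[4-methoxy-3,5-bis(triisopropylsilyloxy)phenyl]-4-(triisopropylsilyloxy)chromane
Product: 20 cis-(2S*,4S*)-7-(benzyloxy)-2-[3,5-bis(benzyloxy)-4-methoxyphenyl]-5,8-dimethoxychroman-4-ol (racemic), via desilylated flavan-4-ol triol 19 (not isolated)
Conditions: TBAF, THF, 0 °C → rt; then BnBr, K2CO3, DMF, rt
Reagents that add atoms: benzyl bromide, BrCc1ccccc1
Why: Fluoride cleaves the two aryl silyl ethers and the secondary silyl ether. The phenoxides of 19 are then benzylated (Williamson) while the far less acidic C4 alcohol stays free. Ring B is thereby masked for the oxidation, and all three phenol protecting groups become removable in one hydrogenolysis.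

Step 12
Reactants: 20 cis-(2S*,4S*)-7-(benzyloxy)-2-[3,5-bis(benzyloxy)-4-methoxyphenyl]-5,8-dimethoxychroman-4-ol
Product: 22 7-(benzyloxy)-2-[3,5-bis(benzyloxy)-4-methoxyphenyl]-5,8-dimethoxy-4H-chromen-4-one, via flavanone 21 (not isolated)
Conditions: DDQ (3 equiv), 1,4-dioxane, rt → 100 °C
Reagents that add atoms: none
Why: DDQ abstracts hydride from the carbinol C–H, which is benzylic to the electron-rich ring A, to give flavanone 21. On heating it dehydrogenates C2–C3, the established DDQ conversion of flavanones into flavones. Both stereocentres disappear and no free phenol is present.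

Step 13
Reactants: 22 7-(benzyloxy)-2-[3,5-bis(benzyloxy)-4-methoxyphenyl]-5,8-dimethoxy-4H-chromen-4-one
Product: 23 2-(3,5-dihydroxy-4-methoxyphenyl)-7-hydroxy-5,8-dimethoxy-4H-chromen-4-one (CNP0218554.0)
Conditions: H2 (1 atm), 10% Pd/C, EtOAc/MeOH, rt
Reagents that add atoms: none
Why: Hydrogenolysis of three aryl benzyl ethers over palladium. The conjugated, electron-rich pyranone double bond is reduced much more slowly, and the methyl ethers, including the Lewis acid-sensitive C5 methoxy group, are untouched.

## Compound list

1 | methyl 3,5-dihydroxy-4-methoxybenzoate | COC(=O)c1cc(O)c(OC)c(O)c1 | starting material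
2 | methyl 4-methoxy-3,5-bis(triisopropylsilyloxy)benzoate | COC(=O)c1cc(O[Si](C(C)C)(C(C)C)C(C)C)c(OC)c(O[Si](C(C)C)(C(C)C)C(C)C)c1 | intermediate
3 | [4-methoxy-3,5-bis(triisopropylsilyloxy)phenyl]methanol | OCc1cc(O[Si](C(C)C)(C(C)C)C(C)C)c(OC)c(O[Si](C(C)C)(C(C)C)C(C)C)c1 | intermediate
4 | 4-methoxy-3,5-bis(triisopropylsilyloxy)benzaldehyde | O=Cc1cc(O[Si](C(C)C)(C(C)C)C(C)C)c(OC)c(O[Si](C(C)C)(C(C)C)C(C)C)c1 | intermediate
5 | (E)-1-methoxy-3-(trimethylsilyloxy)buta-1,3-diene | CO/C=C/C(=C)O[Si](C)(C)C | starting material
6 | 6-methoxy-2-[4-methoxy-3,5-bis(triisopropylsilyloxy)phenyl]-4-(trimethylsilyloxy)-3,6-dihydro-2H-pyran (racemic, C6 epimers) | COC1C=C(O[Si](C)(C)C)CC(c2cc(O[Si](C(C)C)(C(C)C)C(C)C)c(OC)c(O[Si](C(C)C)(C(C)C)C(C)C)c2)O1 | intermediate (not isolated)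
7 | 2-[4-methoxy-3,5-bis(triisopropylsilyloxy)phenyl]-2,3-dihydro-4H-pyran-4-one (racemic, one enantiomer drawn) | O=C1C=CO[C@H](c2cc(O[Si](C(C)C)(C(C)C)C(C)C)c(OC)c(O[Si](C(C)C)(C(C)C)C(C)C)c2)C1 | intermediate
8 | cis-(2S*,4S*)-2-[4-methoxy-3,5-bis(triisopropylsilyloxy)phenyl]-3,4-dihydro-2H-pyran-4-ol (racemic, one enantiomer drawn) | C1=CO[C@H](c2cc(O[Si](C(C)C)(C(C)C)C(C)C)c(OC)c(O[Si](C(C)C)(C(C)C)C(C)C)c2)C[C@@H]1O | intermediate
9 | cis-(2S*,4S*)-2-[4-methoxy-3,5-bis(triisopropylsilyloxy)phenyl]-4-(triisopropylsilyloxy)-3,4-dihydro-2H-pyran (racemic, one enantiomer drawn) | C1=CO[C@H](c2cc(O[Si](C(C)C)(C(C)C)C(C)C)c(OC)c(O[Si](C(C)C)(C(C)C)C(C)C)c2)C[C@@H]1O[Si](C(C)C)(C(C)C)C(C)C | intermediate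
10 | squaric acid (3,4-dihydroxycyclobut-3-ene-1,2-dione) | OC1=C(O)C(=O)C1=O | starting material
11 | 3,4-bis(benzyloxy)cyclobut-3-ene-1,2-dione | O=C1C(=O)C(OCc2ccccc2)=C1OCc1ccccc1 | intermediate
12 | 2,3-bis(benzyloxy)-4-hydroxycyclobut-2-en-1-one (racemic) | O=C1C(OCc2ccccc2)=C(OCc2ccccc2)C1O | intermediate (not isolated)
13 | 3-(benzyloxy)cyclobut-3-ene-1,2-dione | O=C1C=C(OCc2ccccc2)C1=O | intermediate
14 | {cis-2-[4-methoxy-3,5-bis(triisopropylsilyloxy)phenyl]-4-(triisopropylsilyloxy)-3,4-dihydro-2H-pyran-6-yl}lithium | C1=C([Li])O[C@H](c2cc(O[Si](C(C)C)(C(C)C)C(C)C)c(OC)c(O[Si](C(C)C)(C(C)C)C(C)C)c2)C[C@@H]1O[Si](C(C)C)(C(C)C)C(C)C | intermediate (not isolated)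
15 | 3-(benzyloxy)-4-hydroxy-4-{cis-2-[4-methoxy-3,5-bis(triisopropylsilyloxy)phenyl]-4-(triisopropylsilyloxy)-3,4-dihydro-2H-pyran-6-yl}cyclobut-2-en-1-one (carbinol epimers) | C1=C(C2(O)C(=O)C=C2OCc2ccccc2)O[C@H](c2cc(O[Si](C(C)C)(C(C)C)C(C)C)c(OC)c(O[Si](C(C)C)(C(C)C)C(C)C)c2)C[C@@H]1O[Si](C(C)C)(C(C)C)C(C)C | intermediate (not isolated)
16 | (Z)-3-(benzyloxy)-4-hydroxy-4-{cis-2-[4-methoxy-3,5-bis(triisopropylsilyloxy)phenyl]-4-(triisopropylsilyloxy)-3,4-dihydro-2H-pyran-6-yl}buta-1,3-dien-1-one | C1=C(/C(O)=C(OCc2ccccc2)\C=C=O)O[C@H](c2cc(O[Si](C(C)C)(C(C)C)C(C)C)c(OC)c(O[Si](C(C)C)(C(C)C)C(C)C)c2)C[C@@H]1O[Si](C(C)C)(C(C)C)C(C)C | intermediate (not isolated)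
17 | cis-(2S*,4S*)-7-(benzyloxy)-2-[4-methoxy-3,5-bis(triisopropylsilyloxy)phenyl]-4-(triisopropylsilyloxy)chromane-5,8-diol (racemic, one enantiomer drawn) | c12c(O)cc(OCc3ccccc3)c(O)c1O[C@H](c1cc(O[Si](C(C)C)(C(C)C)C(C)C)c(OC)c(O[Si](C(C)C)(C(C)C)C(C)C)c1)C[C@@H]2O[Si](C(C)C)(C(C)C)C(C)C | intermediate
18 | cis-(2S*,4S*)-7-(benzyloxy)-5,8-dimethoxy-2-[4-methoxy-3,5-bis(triisopropylsilyloxy)phenyl]-4-(triisopropylsilyloxy)chromane (racemic, one enantiomer drawn) | c12c(OC)cc(OCc3ccccc3)c(OC)c1O[C@H](c1cc(O[Si](C(C)C)(C(C)C)C(C)C)c(OC)c(O[Si](C(C)C)(C(C)C)C(C)C)c1)C[C@@H]2O[Si](C(C)C)(C(C)C)C(C)C | intermediate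
19 | cis-(2S*,4S*)-7-(benzyloxy)-2-(3,5-dihydroxy-4-methoxyphenyl)-5,8-dimethoxychroman-4-ol (racemic, one enantiomer drawn) | c12c(OC)cc(OCc3ccccc3)c(OC)c1O[C@H](c1cc(O)c(OC)c(O)c1)C[C@@H]2O | intermediate (not isolated)
20 | cis-(2S*,4S*)-7-(benzyloxy)-2-[3,5-bis(benzyloxy)-4-methoxyphenyl]-5,8-dimethoxychroman-4-ol (racemic, one enantiomer drawn) | c12c(OC)cc(OCc3ccccc3)c(OC)c1O[C@H](c1cc(OCc3ccccc3)c(OC)c(OCc3ccccc3)c1)C[C@@H]2O | intermediate
21 | 7-(benzyloxy)-2-[3,5-bis(benzyloxy)-4-methoxyphenyl]-5,8-dimethoxychroman-4-one (racemic, one enantiomer drawn) | c12c(OC)cc(OCc3ccccc3)c(OC)c1O[C@H](c1cc(OCc3ccccc3)c(OC)c(OCc3ccccc3)c1)CC2=O | intermediate (not isolated)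
22 | 7-(benzyloxy)-2-[3,5-bis(benzyloxy)-4-methoxyphenyl]-5,8-dimethoxy-4H-chromen-4-one | COc1c(OCc2ccccc2)cc(-c2cc(=O)c3c(OC)cc(OCc4ccccc4)c(OC)c3o2)cc1OCc1ccccc1 | intermediate
23 | 2-(3,5-dihydroxy-4-methoxyphenyl)-7-hydroxy-5,8-dimethoxy-4H-chromen-4-one (CNP0218554.0) | COc1c(O)cc(-c2cc(=O)c3c(OC)cc(O)c(OC)c3o2)cc1O | target

## Step count and risks

Total: 13 steps. Longest linear sequence: 11 steps (steps 1–6 and 9–13, from 1). The two-step branch from squaric acid (steps 7 and 8) joins in step 9.

**Step 9 (key step).** The most likely failure is in the metallation: t-BuLi may remove the benzylic C2 hydrogen, which is also next to the ring oxygen, in competition with the C6 vinyl hydrogen, or lithiation at C6 may remain incomplete, so that little of the required anion reaches 13. Secondary risks are addition at the vinylogous ester carbon of 13 and aerial oxidation of the hydroquinone during isolation.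

Fallback, from 9 back to 14 (and so to 17), with no deprotonation of 9:
- Benzenesulfinic acid is added across the enol ether of 9 to give the anomeric sulfone 2-[4-methoxy-3,5-bis(triisopropylsilyloxy)phenyl]-6-(phenylsulfonyl)-4-(triisopropylsilyloxy)tetrahydro-2H-pyran F1.
- The C–H next to sulfur in F1 is far more acidic than the benzylic one and is removed by n-BuLi at −78 °C. Trapping with Bu3SnCl and elimination of benzenesulfinic acid with i-Pr2NEt gives tributyl{cis-2-[4-methoxy-3,5-bis(triisopropylsilyloxy)phenyl]-4-(triisopropylsilyloxy)-3,4-dihydro-2H-pyran-6-yl}stannane F2.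
- Tin–lithium exchange on F2 with n-BuLi at −78 °C gives 14 regiospecifically, and addition to 13 and thermolysis follow as in step 9.

**Step 12.** Hydride abstraction may not stay at C4: attack at the C2–H or at the benzylic positions of the ether groups at 100 °C would erode the material, or the dehydrogenation may stall at the flavanone stage.

Fallback, from 20 back to 22, separating the two events and changing the mechanism of the second: Dess–Martin periodinane oxidises 20 to 21, which is then isolated, and iodine in DMSO at 120 °C (α-iodination and elimination) converts 21 into 22. No new compound is involved.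

**Step 13.** The pyranone double bond may be saturated while the hindered O7 benzyl ether is still being cleaved.

Fallback, from 22 back to 23: hydrogenation is run to complete debenzylation, accepting reduction to 2-(3,5-dihydroxy-4-methoxyphenyl)-7-hydroxy-5,8-dimethoxychroman-4-one F3. F3 is re-dehydrogenated with iodine in DMSO, a method that tolerates free phenols, to give 23.

**Step 8.** A second hydride may add, or the benzyl vinylogous ester may be hydrolysed during the acid-induced transposition, with loss of the benzyl group.

Fallback, from 11 back to 13: cyanide-catalysed reaction of 11 with Me3Si–SnBu3 replaces one benzyloxy group by tin to give 3-(benzyloxy)-4-(tributylstannyl)cyclobut-3-ene-1,2-dione F4. Protodestannylation of F4 with HCl in CH2Cl2 gives 13 without any hydride reagent.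

**Step 10.** Under base the hydroquinone may be oxidised by traces of air to the quinone, and alkylation of O5 next to the bulky silyloxy-bearing C4 may be slow.

Fallback, from 9 and 13 back to 18, so that no free hydroquinone is handled:
- Step 9 is repeated, but the lithium alkoxide of the adduct is methylated with MeOTf at −78 °C before work-up to give 3-(benzyloxy)-4-methoxy-4-{cis-2-[4-methoxy-3,5-bis(triisopropylsilyloxy)phenyl]-4-(triisopropylsilyloxy)-3,4-dihydro-2H-pyran-6-yl}cyclobut-2-en-1-one F5.
- Thermolysis of F5 in toluene gives the air-stable monomethyl ether cis-7-(benzyloxy)-8-methoxy-2-[4-methoxy-3,5-bis(triisopropylsilyloxy)phenyl]-4-(triisopropylsilyloxy)chroman-5-ol F6.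
- Methylation of F6 at O5 with MeI and K2CO3 gives 18.

## Further compounds

F1 | step 9 | 2-[4-methoxy-3,5-bis(triisopropylsilyloxy)phenyl]-6-(phenylsulfonyl)-4-(triisopropylsilyloxy)tetrahydro-2H-pyran (2,4-cis, C6 epimers, racemic) | C1C(S(=O)(=O)c2ccccc2)O[C@H](c2cc(O[Si](C(C)C)(C(C)C)C(C)C)c(OC)c(O[Si](C(C)C)(C(C)C)C(C)C)c2)C[C@@H]1O[Si](C(C)C)(C(C)C)C(C)C
F2 | step 9 | tributyl{cis-2-[4-methoxy-3,5-bis(triisopropylsilyloxy)phenyl]-4-(triisopropylsilyloxy)-3,4-dihydro-2H-pyran-6-yl}stannane (racemic) | C1=C([Sn](CCCC)(CCCC)CCCC)O[C@H](c2cc(O[Si](C(C)C)(C(C)C)C(C)C)c(OC)c(O[Si](C(C)C)(C(C)C)C(C)C)c2)C[C@@H]1O[Si](C(C)C)(C(C)C)C(C)C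
F0 | step 12 | none | none
F3 | step 13 | 2-(3,5-dihydroxy-4-methoxyphenyl)-7-hydroxy-5,8-dimethoxychroman-4-one (racemic) | COc1c(O)cc(C2CC(=O)c3c(OC)cc(O)c(OC)c3O2)cc1O
F4 | step 8 | 3-(benzyloxy)-4-(tributylstannyl)cyclobut-3-ene-1,2-dione | O=C1C(=O)C([Sn](CCCC)(CCCC)CCCC)=C1OCc1ccccc1
F5 | step 10 | 3-(benzyloxy)-4-methoxy-4-{cis-2-[4-methoxy-3,5-bis(triisopropylsilyloxy)phenyl]-4-(triisopropylsilyloxy)-3,4-dihydro-2H-pyran-6-yl}cyclobut-2-en-1-one (racemic, epimers at the quaternary carbon) | C1=C(C2(OC)C(=O)C=C2OCc2ccccc2)O[C@H](c2cc(O[Si](C(C)C)(C(C)C)C(C)C)c(OC)c(O[Si](C(C)C)(C(C)C)C(C)C)c2)C[C@@H]1O[Si](C(C)C)(C(C)C)C(C)C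
F6 | step 10 | cis-(2S*,4S*)-7-(benzyloxy)-8-methoxy-2-[4-methoxy-3,5-bis(triisopropylsilyloxy)phenyl]-4-(triisopropylsilyloxy)chroman-5-ol (racemic) | c12c(O)cc(OCc3ccccc3)c(OC)c1O[C@H](c1cc(O[Si](C(C)C)(C(C)C)C(C)C)c(OC)c(O[Si](C(C)C)(C(C)C)C(C)C)c1)C[C@@H]2O[Si](C(C)C)(C(C)C)C(C)C
A1 | alternative 1 | 7-(benzyloxy)-2-[3,5-bis(benzyloxy)-4-methoxyphenyl]-5,8-dimethoxy-4H-chromen-4-one | COc1c(OCc2ccccc2)cc(-c2cc(=O)c3c(OC)cc(OCc4ccccc4)c(OC)c3o2)cc1OCc1ccccc1
A2 | alternative 1 | 4-(benzyloxy)-2-hydroxy-3,6-dimethoxybenzaldehyde | O=Cc1c(O)c(OC)c(OCc2ccccc2)cc1OC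
A3 | alternative 1 | 1-[3,5-bis(benzyloxy)-4-methoxyphenyl]-2-[dimethyl(oxo)-λ6-sulfanylidene]ethan-1-one | COc1c(OCc2ccccc2)cc(C(=O)C=S(C)(C)=O)cc1OCc1ccccc1
A4 | alternative 2 | 7-(benzyloxy)-2-[3,5-bis(benzyloxy)-4-methoxyphenyl]-5,8-dihydroxy-4H-chromen-4-one | COc1c(OCc2ccccc2)cc(-c2cc(=O)c3c(O)cc(OCc4ccccc4)c(O)c3o2)cc1OCc1ccccc1
A5 | alternative 2 | 1-[4-(benzyloxy)-2,5-dimethoxyphenyl]-3-[3,5-bis(benzyloxy)-4-methoxyphenyl]propane-1,3-dione | COc1cc(OCc2ccccc2)c(OC)cc1C(=O)CC(=O)c1cc(OCc2ccccc2)c(OC)c(OCc2ccccc2)c1
A6 | alternative 2 | 2-(benzyloxy)-5-{3-[3,5-bis(benzyloxy)-4-methoxyphenyl]-3-oxopropanoyl}cyclohexa-2,5-diene-1,4-dione | O=C1C=C(OCc2ccccc2)C(=O)C=C1C(=O)CC(=O)c1cc(OCc2ccccc2)c(OC)c(OCc2ccccc2)c1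
A7 | alternative 3 | 2-[3,5-bis(benzyloxy)-4-methoxyphenyl]-7-hydroxy-5,8-dimethoxy-4H-chromen-4-one | COc1c(OCc2ccccc2)cc(-c2cc(=O)c3c(OC)cc(O)c(OC)c3o2)cc1OCc1ccccc1
A8 | alternative 3 | 4-iodo-2,5-dimethoxybenzene-1,3-diol | COc1cc(O)c(OC)c(O)c1I
A9 | alternative 3 | 1,3-bis(benzyloxy)-5-ethynyl-2-methoxybenzene | C#Cc1cc(OCc2ccccc2)c(OC)c(OCc2ccccc2)c1
A10 | alternative 3 | carbon monoxide | [C-]#[O+]
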